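## Structural features

Eudesmane numbering is used throughout: ring A is C1–C5 and C10, ring B is C5–C10.

The target is a 5βH-eudesmane. Its two six-membered carbocycles are cis-fused through the C5–C10 bond, with the angular methyl on C10 and the hydrogen on C5 both β. Ring A carries a cis-3α,4α-diol in differentiated form: a secondary angelate ((Z)-2-methylbut-2-enoate) on C3 and a tertiary acetate on C4, which also bears a β-methyl group. Ring B carries the C8 ketone, flanked by C7 (β-isopropyl) and by the C9 methylene next to quaternary C10. Four of the five stereocentres are contiguous (C3, C4, C5, C10) and two of them are fully substituted. The fifth, C7, is α to the ketone and epimerisable, but 7β (equatorial isopropyl in the conformer that keeps the C4 and C10 methyl groups apart) is the stable epimer. The fragile parts are the angelate (Z-to-E isomerisation under basic, nucleophilic or hot acidic conditions), the pair of cis-vicinal esters (acyl migration) and the tertiary acetate. The real difficulty is the cis ring fusion next to an oxygenated quaternary C4 with the correct facial relationship, and then esterifying the two hydroxyls differently. The key step exploits two facts: C3, C4, C5, C10, C9 and C8 are the six ring carbons of an oxidised 2,4-dimethylphenol once the C3–C8 bond is restored, and the C3 ketone with a C8=C9 alkene (a δ,ε-unsaturated ketone) is the retron of an oxy-Cope rearrangement of a bicyclo[2.2.2]octenol.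

## Logic of the disconnections

**22 ⇒ 21.** The O4–acetyl bond is cut first. The tertiary acetate is the most hindered and most migration-prone ester, so it goes on last. This leaves 21 with one free tertiary hydroxyl. The forward step must acylate an axial tertiary alcohol without acyl exchange with O3 and without touching the Z alkene.

**21 ⇒ 18 + 19.** The O3–acyl bond is cut. A secondary equatorial hydroxyl beside a tertiary one can be distinguished by sterics alone, so no protecting group is needed. The acyl unit comes from 19 and the core becomes the diol ketone 18. The forward step must activate 19 without Z-to-E isomerisation.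

**18 ⇒ 17.** The two hydroxyls are traced back to benzylic ethers (O3–CH2Ph and O4–CH2OCH2Ph). Both fall in one neutral hydrogenolysis. This avoids acid, which with a cis O3/O4 pair and an acid-labile alkoxymethyl ether on O4 would invite closure to a cyclic formaldehyde acetal. The hydrogenolysis must precede any alkene and must spare the ketone.

**17 ⇒ 16 ⇒ 14.** The C8 carbonyl is retraced to the C8 alcohol and then to the C8=C9 alkene (C8–O cut). An isolated alkene is what the key step leaves in ring B. The forward step must put oxygen on C8 and not C9; the face is irrelevant.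

**14 ⇒ 13 ⇒ 12.** The O3–benzyl bond and then the C3–H bond are removed, giving the C3 ketone. Together with the C8=C9 alkene this is the oxy-Cope retron. The forward reduction must deliver hydride to the β face.

**12 ⇒ 9 (through 11 and 10).** C1–C10 is cut and C3–C8 reconnected. This removes ring A and the quaternary stereocentre C10 in one operation and turns the cis-decalin into a bicyclo[2.2.2]octene whose bridges fix the relative configuration. The forward step needs the vinyl group on the side of the C9=C10 bridge and O4 on the other side. It also needs an O4 substituent that is inert to KH and cannot migrate to the neighbouring alkoxide.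

**9 ⇒ 7 + 8.** The C2–C3 bond is cut; C1 and C2 come from a two-carbon nucleophile. Attack must occur on the ketone face anti to the ethano bridge.

**7 ⇒ 6 ⇒ 5.** The O4–CH2 bond is cut and the free hydroxyl is traced back to the acetate that dearomatisation installs. The acetate cannot survive 8 or KH. The exchange must be mild enough to avoid α-ketol rearrangement.

**5 ⇒ 4.** No bond is cut; the enantiomers are separated. 4 is the earliest rigid, stable intermediate, and every later stereocentre is relayed from it. A chiral stationary phase must resolve it and the absolute configuration must be assigned once.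

**4 ⇒ 2 + 3.** C5–C6 and C7–C8 are cut (retro-Diels–Alder). C6, C7 and the isopropyl group come from 3, leaving a planar dienone with one stereocentre. The forward step needs isopropyl next to the α-keto bridgehead, addition syn to the acetoxy group, and endo orientation.

**2 ⇒ 1.** The C4–O bond is cut, restoring the aromatic ring. The forward step must oxygenate the methyl-bearing ortho carbon.

## Other disconnections considered

**Alternative 1:** Ring B is cut at C7–C8 and C8–C9, so that C8 is excised, leading back to the cis-hydrindanone A2. In the forward direction Me3SiCHN2 with BF3·OEt2 would insert C8 between the carbonyl carbon C9 and C7 to give decalinone A1.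
- In favour: A2 belongs to a family available as single enantiomers by proline-catalysed annulation, so no resolution is needed. On this point the alternative is better than the chosen plan. The cis fusion would come from hydrogenation and the chemistry is scalable.
- Against: A1 has its ketone on C9 and not C8, has no isopropyl on C7 and no oxygen on C4. A 1,2-carbonyl transposition, a C7 alkylation and a C4 hydroxylation would all remain. The insertion must also favour migration of C7 over quaternary C10 and stop after one homologation.
- Comparison: structurally, the chosen cycloadduct already holds C4–O, the C7 isopropyl and a marker for C8, whereas A1 is only the bicyclic core. Mechanistically, the insertion depends on migratory aptitude, while the sigmatropic shift is geometrically constrained. In step count the alternative should be clearly longer after its key step.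

**Alternative 2:** The C5–C6 bond is cut, giving cyclohexenone A4 with a (1-hydroxycyclopropyl)methyl group on quaternary C10. Forward, Et2Zn would open the cyclopropanol to the zinc homoenolate, and catalytic CuBr·SMe2 with Me3SiCl would drive conjugate addition of C6 to C5. This closes ring B and gives A3 with the C8 ketone and a C3=C4 silyl enol ether.
- In favour: the C8 carbonyl arrives at the right carbon and oxidation level with no redox steps, which is better than the chosen plan. The silyl enol ether is well placed for a Rubottom oxidation to install the C4 oxygen. A cis fusion is the expected outcome of a tethered conjugate addition, so the two plans are equal on ring-fusion control.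
- Against: A3 has no isopropyl group, and alkylating C7 rather than C9 on a ketone with two methylene neighbours is not regiocontrolled. A4 needs an enantioselective synthesis of its quaternary centre. The face of the C4 oxidation is not enforced. Intramolecular homoenolate conjugate additions have limited precedent and compete with protonation.
- Comparison: structurally it builds ring B while the chosen plan builds ring A. Mechanistically it is less secure. Its step economy is better at C8, worse at C7 and C4, and probably no better overall.

**Alternative 3:** Ring A is cut at C3–C4, giving keto aldehyde A6: a ring B cyclohexane with methyl and 3-oxopropyl on C10, acetyl on C5 and C8 masked as a dioxolane. Forward, SmI2 with tert-butanol would form the aldehyde ketyl, which adds to the ketone through a samarium-bridged array to give cis-diol A5.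
- In favour: one step would make ring A, both carbinol centres and their cis relationship, with C7 and C8 already in place. Only deketalisation and two esterifications would remain. This endgame is shorter than that of the chosen plan and needs no protecting-group exchange at C4.
- Against: the ring fusion depends on the enolisable C5 acetyl centre and is not enforced by the mechanism. Two cis-diols are possible and the facial sense relative to the C10 methyl is uncertain. No short enantioselective route to A6 is apparent, since C5 and quaternary C10 are adjacent and neither is activated by the C8 carbonyl in the useful sense.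
- Comparison: it is better after the key step, and worse before it and in stereochemical security. The chosen plan obtains the cis fusion from geometry.

Key step: step 7

**Assumption:** the enantiomer collected in step 3 is the (1R,3S,4S,7R) one. Which band this is must be assigned once, for example by anomalous-dispersion X-ray analysis of a crystalline derivative.

**Remarks on the design:**
- The descriptors of 9, 12 and 22 were checked against each other and are consistent with a suprafacial shift; no stereochemical error was found.
- The endo isopropyl group of the cycloadduct maps onto 7β, which is both the target configuration and the stable epimer next to the C8 ketone. No separate C7 equilibration step is therefore planned.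
- O4 is carried as a benzyloxymethyl ether and O3 as a benzyl ether. Neither can migrate, both survive KH, and both are removed together by hydrogenolysis. An acid-labile alkoxymethyl ether on O4 would need acid beside a cis oxygen at the end.

## Route

Step 1
Reactants: 1 2,4-dimethylphenol
Product: 2 (±)-6-acetoxy-4,6-dimethylcyclohexa-2,4-dien-1-one
Conditions: Pb(OAc)4, AcOH/CH2Cl2, 0 °C to rt; used at once
Reagents that add atoms: lead tetraacetate, CC(=O)O[Pb](OC(C)=O)(OC(C)=O)OC(C)=O
Why: Wessely acetoxylation: the phenol exchanges onto tetravalent lead and an acetate ligand is delivered to the methyl-bearing ortho carbon, which dearomatises the ring and creates the future C4 as a racemic oxygenated quaternary centre. The 4-methyl group on the diene slows self-dimerisation; isomeric acetoxylation products are inert in step 2 and are removed there.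

Step 2
Reactants: 2 (±)-6-acetoxy-4,6-dimethylcyclohexa-2,4-dien-1-one; 3 3-methylbut-1-ene
Product: 4 (±)-(1R*,3S*,4S*,7R*)-3-acetoxy-7-isopropyl-3,5-dimethylbicyclo[2.2.2]oct-5-en-2-one (acetoxy toward the C7–C8 bridge, 3-methyl toward the C5=C6 bridge, isopropyl on C7 pointing to the C5=C6 bridge)
Conditions: 3 (20 equiv), toluene, sealed vessel, 100 °C
Reagents that add atoms: none
Why: Diels–Alder reaction of a cyclohexa-2,4-dienone with a monosubstituted alkene: the CH2 terminus bonds to the diene carbon remote from the carbonyl (larger LUMO coefficient), which places isopropyl next to the α-keto bridgehead. The alkene should add to the face bearing the acetoxy group (anti to the methyl) with isopropyl endo, so C1, C4 and C7 are set relative to C3; minor isomers are removed by chromatography.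

Step 3
Reactants: 4 (±)-(1R*,3S*,4S*,7R*)-3-acetoxy-7-isopropyl-3,5-dimethylbicyclo[2.2.2]oct-5-en-2-one
Product: 5 (1R,3S,4S,7R)-3-acetoxy-7-isopropyl-3,5-dimethylbicyclo[2.2.2]oct-5-en-2-one
Conditions: preparative SFC, amylose tris(3,5-dimethylphenylcarbamate) phase, CO2/MeOH, 35 °C
Reagents that add atoms: none
Why: Chromatographic resolution on a chiral stationary phase separates the enantiomers without touching any bond; a rigid, stable ketone with a β,γ-unsaturated carbonyl chromophore is a suitable substrate, and resolving here wastes the least material.

Step 4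
Reactants: 5 (1R,3S,4S,7R)-3-acetoxy-7-isopropyl-3,5-dimethylbicyclo[2.2.2]oct-5-en-2-one
Product: 6 (1R,3S,4S,7R)-3-hydroxy-7-isopropyl-3,5-dimethylbicyclo[2.2.2]oct-5-en-2-one
Conditions: K2CO3 (0.2 equiv), MeOH, 0 °C
Reagents that add atoms: none
Why: Base-catalysed methanolysis (transesterification) of an α-acyloxy ketone, an activated ester. Both α-carbons of the ketone are non-enolisable (bridgehead and quaternary), so no stereocentre can be lost, and the low temperature guards against α-ketol rearrangement.

Step 5
Reactants: 6 (1R,3S,4S,7R)-3-hydroxy-7-isopropyl-3,5-dimethylbicyclo[2.2.2]oct-5-en-2-one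
Product: 7 (1R,3S,4S,7R)-3-(benzyloxymethoxy)-7-isopropyl-3,5-dimethylbicyclo[2.2.2]oct-5-en-2-one
Conditions: BnOCH2Cl, iPr2NEt, Bu4NI (cat.), ClCH2CH2Cl, 60 °C
Reagents that add atoms: benzyl chloromethyl ether, ClCOCc1ccccc1
Why: Alkylation of the tertiary alcohol with an α-chloro ether under amine base (Williamson-type, iodide-catalysed). The acetal is stable to Grignard reagents and KH, cannot migrate to a neighbouring alkoxide and is later cleaved by hydrogenolysis.

Step 6
Reactants: 7 (1R,3S,4S,7R)-3-(benzyloxymethoxy)-7-isopropyl-3,5-dimethylbicyclo[2.2.2]oct-5-en-2-one; 8 vinylmagnesium bromide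
Product: 9 (1R,2R,3S,4S,7R)-3-(benzyloxymethoxy)-7-isopropyl-3,5-dimethyl-2-vinylbicyclo[2.2.2]oct-5-en-2-ol (vinyl syn to the C5=C6 bridge; both oxygens toward the C7–C8 bridge)
Conditions: 8, THF, −78 to 0 °C; aq. NH4Cl
Reagents that add atoms: none
Why: Grignard 1,2-addition to a non-enolisable ketone: the exo hydrogens of the ethano bridge and the adjacent benzyloxymethoxy group shield one face, so attack should come from the side of the etheno bridge. This sets C2 as R with the vinyl group syn to the alkene, as the next step requires.

Step 7
Reactants: 9 (1R,2R,3S,4S,7R)-3-(benzyloxymethoxy)-7-isopropyl-3,5-dimethyl-2-vinylbicyclo[2.2.2]oct-5-en-2-ol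
Product: 12 4α-(benzyloxymethoxy)-5βH,7αH-eudesm-8-en-3-one (cis-fused; 4β-methyl, 10β-methyl, 7β-isopropyl), via potassium alkoxide 10 (not isolated), via potassium enolate 11 (not isolated)
Conditions: KH, 18-crown-6, THF, 0 °C to rt; aq. NH4Cl, −78 °C
Reagents that add atoms: none
Why: Deprotonation gives alkoxide 10, whose charge is freed by the crown ether and weakens the adjacent C3–C8 bond; a concerted suprafacial [3,3] shift then breaks C3–C8, forms C8=C9 and joins the vinyl terminus C1 to C10, giving enolate 11, which is protonated at C2 on quench. The closest known reaction type is the anionic oxy-Cope rearrangement of 2-vinylbicyclo[2.2.2]oct-5-en-2-ols to cis-decalinones. Ring A (C1–C2–C3–C4–C5–C10) closes by this sigmatropic C1–C10 bond formation through the boat-shaped six-atom array that the bicycle enforces, not by an ionic cyclisation, while ring B is the existing six-membered ring formed by the etheno and ethano bridges. The one new stereocentre, quaternary C10, is fixed by geometry: C1 can reach C10 only on the alkene face turned toward the carbinol bridge, the same side from which C4 is attached to C5, so the fusion must be cis (10β-methyl, 5β-H). C4, C5 and C7 are not touched. The selectivity needed is positional (vinyl syn to the C9=C10 bridge) and was secured in step 6. The O4 acetal has no acidic or migrating function, and quaternary C4 leaves C2 as the only site of enolate protonation.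

Step 8
Reactants: 12 4α-(benzyloxymethoxy)-5βH,7αH-eudesm-8-en-3-one
Product: 13 4α-(benzyloxymethoxy)-5βH,7αH-eudesm-8-en-3α-ol
Conditions: NaBH4, MeOH, −20 to 0 °C
Reagents that add atoms: none
Why: Borohydride reduction of a cyclohexanone by axial attack from the β face, anti to the axial C4–O bond (Felkin–Anh polar effect) and analogous to 3-oxo-5β-steroids. This should give the equatorial 3α-alcohol, cis to the C4 oxygen.

Step 9
Reactants: 13 4α-(benzyloxymethoxy)-5βH,7αH-eudesm-8-en-3α-ol
Product: 14 3α-benzyloxy-4α-(benzyloxymethoxy)-5βH,7αH-eudesm-8-ene
Conditions: NaH, BnBr, Bu4NI (cat.), THF/DMF, 0 °C to rt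
Reagents that add atoms: benzyl bromide, BrCc1ccccc1
Why: Williamson etherification of the secondary alkoxide; no carbonyl is present at this stage. The benzyl ether is chosen because it is cleaved together with the O4 acetal in step 12.

Step 10
Reactants: 14 3α-benzyloxy-4α-(benzyloxymethoxy)-5βH,7αH-eudesm-8-ene
Product: 16 3α-benzyloxy-4α-(benzyloxymethoxy)-5βH,7αH-eudesman-8β-ol, via 8β-alkylborane 15 (not isolated)
Conditions: BH3·THF, THF, 0 °C to rt; then NaOH, H2O2, 0 °C to rt
Reagents that add atoms: hydrogen peroxide, OO (oxygen on C8); borane–tetrahydrofuran, B.C1CCOC1 (boron only in 15, hydrogen to C9)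
Why: Hydroboration–oxidation: borane should add syn from the convex β face, with boron on C8 because C9 adjoins quaternary C10 whose axial methyl lies on that face. Oxidation with retention gives the 8β-alcohol, a centre that is removed in step 11.

Step 11
Reactants: 16 3α-benzyloxy-4α-(benzyloxymethoxy)-5βH,7αH-eudesman-8β-ol
Product: 17 3α-benzyloxy-4α-(benzyloxymethoxy)-5βH,7αH-eudesman-8-one
Conditions: Dess–Martin periodinane, NaHCO3, CH2Cl2, rt
Reagents that add atoms: none
Why: Dess–Martin oxidation of a secondary alcohol under buffered conditions; C7 keeps its β-isopropyl group, which is also the favoured (equatorial) epimer beside the new ketone.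

Step 12
Reactants: 17 3α-benzyloxy-4α-(benzyloxymethoxy)-5βH,7αH-eudesman-8-one
Product: 18 3α,4α-dihydroxy-5βH,7αH-eudesman-8-one
Conditions: H2 (1 atm), Pd(OH)2 on carbon, EtOAc/EtOH, rt
Reagents that add atoms: none
Why: Catalytic hydrogenolysis cleaves both benzylic C–O bonds; the hemiformal left on O4 loses formaldehyde spontaneously. The saturated ketone is inert under these conditions, and the step comes before any alkene is introduced.

Step 13
Reactants: 18 3α,4α-dihydroxy-5βH,7αH-eudesman-8-one; 19 angelic acid
Product: 21 4α-hydroxy-8-oxo-5βH,7αH-eudesman-3α-yl angelate, via mixed anhydride 20 (not isolated)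
Conditions: 19, 2,4,6-trichlorobenzoyl chloride, Et3N, toluene, rt; then 18, 75 °C
Reagents that add atoms: none
Why: Yamaguchi esterification: the preformed mixed anhydride should acylate the secondary equatorial 3α-hydroxyl in preference to the hindered tertiary one. Forming the anhydride first and heating without a nucleophilic catalyst is the established way to transfer an angeloyl group without Z-to-E isomerisation.

Step 14
Reactants: 21 4α-hydroxy-8-oxo-5βH,7αH-eudesman-3α-yl angelate
Product: 22 4α-acetoxy-8-oxo-5βH,7αH-eudesman-3α-yl angelate, (3R,4S,5S,7R,10R)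
Conditions: Ac2O, Sc(OSO2CF3)3 (cat.), MeCN, −20 to 0 °C
Reagents that add atoms: acetic anhydride, CC(=O)OC(C)=O
Why: Lewis-acid-catalysed acetylation: the scandium salt activates the anhydride strongly enough to acylate tertiary alcohols at low temperature. The absence of base should prevent acyl exchange between O3 and O4 and leave the angelate geometry intact.

## Compound list

1 | 2,4-dimethylphenol | Cc1ccc(O)c(C)c1 | starting material
2 | (±)-6-acetoxy-4,6-dimethylcyclohexa-2,4-dien-1-one (racemic) | CC(=O)OC1(C)C=C(C)C=CC1=O | intermediate
3 | 3-methylbut-1-ene | C=CC(C)C | starting material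
4 | (±)-(1R*,3S*,4S*,7R*)-3-acetoxy-7-isopropyl-3,5-dimethylbicyclo[2.2.2]oct-5-en-2-one (racemate, both enantiomers written) | O=C1[C@H]2C=C(C)[C@@H]([C@]1(C)OC(C)=O)C[C@@H]2C(C)C.O=C1[C@@H]2C=C(C)[C@H]([C@@]1(C)OC(C)=O)C[C@H]2C(C)C | intermediate
5 | (1R,3S,4S,7R)-3-acetoxy-7-isopropyl-3,5-dimethylbicyclo[2.2.2]oct-5-en-2-one | O=C1[C@H]2C=C(C)[C@@H]([C@]1(C)OC(C)=O)C[C@@H]2C(C)C | intermediate
6 | (1R,3S,4S,7R)-3-hydroxy-7-isopropyl-3,5-dimethylbicyclo[2.2.2]oct-5-en-2-one | O=C1[C@H]2C=C(C)[C@@H]([C@]1(C)O)C[C@@H]2C(C)C | intermediate
7 | (1R,3S,4S,7R)-3-(benzyloxymethoxy)-7-isopropyl-3,5-dimethylbicyclo[2.2.2]oct-5-en-2-one | O=C1[C@H]2C=C(C)[C@@H]([C@]1(C)OCOCc3ccccc3)C[C@@H]2C(C)C | intermediate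
8 | vinylmagnesium bromide | C=C[Mg]Br | starting material
9 | (1R,2R,3S,4S,7R)-3-(benzyloxymethoxy)-7-isopropyl-3,5-dimethyl-2-vinylbicyclo[2.2.2]oct-5-en-2-ol | O[C@]1(C=C)[C@H]2C=C(C)[C@@H]([C@]1(C)OCOCc3ccccc3)C[C@@H]2C(C)C | intermediate
10 | potassium alkoxide of 9 | [K+].[O-][C@]1(C=C)[C@H]2C=C(C)[C@@H]([C@]1(C)OCOCc3ccccc3)C[C@@H]2C(C)C | intermediate
11 | potassium C2=C3 enolate of 12 | [K+].[O-]C1=CC[C@]2(C)C=C[C@@H](C(C)C)C[C@@H]2[C@]1(C)OCOCc3ccccc3 | intermediate
12 | 4α-(benzyloxymethoxy)-5βH,7αH-eudesm-8-en-3-one | O=C1CC[C@]2(C)C=C[C@@H](C(C)C)C[C@@H]2[C@]1(C)OCOCc3ccccc3 | intermediate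
13 | 4α-(benzyloxymethoxy)-5βH,7αH-eudesm-8-en-3α-ol | O[C@@H]1CC[C@]2(C)C=C[C@@H](C(C)C)C[C@@H]2[C@]1(C)OCOCc3ccccc3 | intermediate
14 | 3α-benzyloxy-4α-(benzyloxymethoxy)-5βH,7αH-eudesm-8-ene | c4ccccc4CO[C@@H]1CC[C@]2(C)C=C[C@@H](C(C)C)C[C@@H]2[C@]1(C)OCOCc3ccccc3 | intermediate
15 | [3α-benzyloxy-4α-(benzyloxymethoxy)-5βH,7αH-eudesman-8β-yl]borane | c4ccccc4CO[C@@H]1CC[C@]2(C)C[C@@H]([BH2])[C@@H](C(C)C)C[C@@H]2[C@]1(C)OCOCc3ccccc3 | intermediate
16 | 3α-benzyloxy-4α-(benzyloxymethoxy)-5βH,7αH-eudesman-8β-ol | c4ccccc4CO[C@@H]1CC[C@]2(C)C[C@@H](O)[C@@H](C(C)C)C[C@@H]2[C@]1(C)OCOCc3ccccc3 | intermediate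
17 | 3α-benzyloxy-4α-(benzyloxymethoxy)-5βH,7αH-eudesman-8-one | c4ccccc4CO[C@@H]1CC[C@]2(C)CC(=O)[C@@H](C(C)C)C[C@@H]2[C@]1(C)OCOCc3ccccc3 | intermediate
18 | 3α,4α-dihydroxy-5βH,7αH-eudesman-8-one | O[C@@H]1CC[C@]2(C)CC(=O)[C@@H](C(C)C)C[C@@H]2[C@]1(C)O | intermediate
19 | angelic acid, (Z)-2-methylbut-2-enoic acid | C/C=C(/C)C(=O)O | starting material
20 | angelic 2,4,6-trichlorobenzoic anhydride | C/C=C(/C)C(=O)OC(=O)c1c(Cl)cc(Cl)cc1Cl | intermediate
21 | 4α-hydroxy-8-oxo-5βH,7αH-eudesman-3α-yl angelate | C/C=C(/C)C(=O)O[C@@H]1CC[C@]2(C)CC(=O)[C@@H](C(C)C)C[C@@H]2[C@]1(C)O | intermediate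
22 | 4α-acetoxy-8-oxo-5βH,7αH-eudesman-3α-yl angelate, (3R,4S,5S,7R,10R) | C/C=C(/C)C(=O)O[C@@H]1CC[C@]2(C)CC(=O)[C@@H](C(C)C)C[C@@H]2[C@]1(C)OC(C)=O | target

## Step count and least certain steps

Total step count: 14. Longest linear sequence: 14 steps (1 to 22); 3, 8 and 19 are purchased and enter in steps 2, 6 and 13.

**Step 7 (key step).** The most likely failure is stalling of the sigmatropic shift, because the alkene carbon that receives C1 bears a methyl group and must become quaternary in a crowded boat array. Base-induced decomposition of the alkoxide could follow on forcing. The fallback removes the strong base and sets out from 9. Silylation with N-(trimethylsilyl)imidazole gives the trimethylsilyl ether of 9 F1. This is heated in decalin at about 220 °C in base-washed glass, so that a neutral siloxy-Cope rearrangement gives the trimethylsilyl enol ether of 12 F2. Buffered Bu4NF/AcOH then cleaves it, and the route is rejoined at 12.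

**Step 2.** The cycloaddition of an unactivated, volatile alkene may be too slow relative to self-dimerisation or thermal rearrangement of the dienone, and weak polarisation of the alkene may erode regio- and endo-control. The fallback sets out from 2. But-3-en-2-one, an activated dienophile with reliable ortho/endo selectivity, is used to give the racemic 7-endo-acetyl adduct F3. Lombardo methylenation (Zn, CH2Br2, TiCl4) of the unhindered methyl ketone is non-basic and should not epimerise C7; it gives the racemic 7-endo-isopropenyl adduct F4. Hydrogenation of the 1,1-disubstituted alkene with H2 and RhCl(PPh3)3 then rejoins the route at 4.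

**Step 10.** Loss of regiocontrol (boron on C9) or attack on both faces is possible, since both alkene carbons have branched neighbours. The fallback sets out from 14. N-iodosuccinimide in aqueous THF should give, by reversible iodonium formation and trans-diaxial opening by water at the non-neopentyl C8 from the convex face (Fürst–Plattner rule), 3α-benzyloxy-4α-(benzyloxymethoxy)-9α-iodo-5βH,7αH-eudesman-8β-ol F5. Radical deiodination with Bu3SnH and 2,2'-azobis(2-methylpropionitrile) in toluene at 80 °C rejoins the route at 16.

**Step 13.** Geometric isomerisation of the activated angeloyl donor to the tigloyl isomer, or incomplete acylation of a secondary hydroxyl next to a fully substituted carbon, is the risk. The fallback sets out from 18 and builds the Z alkene on the substrate. Carbodiimide coupling with 2-[bis(2,2,2-trifluoroethoxy)phosphoryl]propanoic acid gives 4α-hydroxy-8-oxo-5βH,7αH-eudesman-3α-yl 2-[bis(2,2,2-trifluoroethoxy)phosphoryl]propanoate F6. A Still–Gennari olefination with acetaldehyde (KN(SiMe3)2, 18-crown-6, THF, −78 °C) should then give the Z ester and rejoin the route at 21.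

**Step 14.** Slow acylation of the axial tertiary hydroxyl, with competing acyl exchange between O3 and O4 or isomerisation of the angelate on forcing, is the risk. The fallback sets out from 18 and reverses the order of esterification. Trimethyl orthoacetate with catalytic pyridinium p-toluenesulfonate gives the cyclic 3α,4α-(1-methoxyethylidene) orthoester of 18 F7. Mild aqueous acetic acid should open it toward the axial ester, as is usual for cis-cyclohexanediol orthoesters, to give 4α-acetoxy-3α-hydroxy-5βH,7αH-eudesman-8-one F8. Acylation of the remaining secondary hydroxyl with 20 under the conditions of step 13 rejoins the route at 22.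

## Further compounds

F1 | step 7 | trimethylsilyl ether of 9 | C[Si](C)(C)O[C@]1(C=C)[C@H]2C=C(C)[C@@H]([C@]1(C)OCOCc3ccccc3)C[C@@H]2C(C)C
F2 | step 7 | trimethylsilyl enol ether of 12 | C[Si](C)(C)OC1=CC[C@]2(C)C=C[C@@H](C(C)C)C[C@@H]2[C@]1(C)OCOCc3ccccc3
F3 | step 2 | (±)-(3S*,4S*)-3-acetoxy-7-endo-acetyl-3,5-dimethylbicyclo[2.2.2]oct-5-en-2-one (racemate) | O=C1[C@H]2C=C(C)[C@@H]([C@]1(C)OC(C)=O)C[C@@H]2C(C)=O.O=C1[C@@H]2C=C(C)[C@H]([C@@]1(C)OC(C)=O)C[C@H]2C(C)=O
F4 | step 2 | (±)-(3S*,4S*)-3-acetoxy-7-endo-isopropenyl-3,5-dimethylbicyclo[2.2.2]oct-5-en-2-one (racemate) | O=C1[C@H]2C=C(C)[C@@H]([C@]1(C)OC(C)=O)C[C@@H]2C(C)=C.O=C1[C@@H]2C=C(C)[C@H]([C@@]1(C)OC(C)=O)C[C@H]2C(C)=C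
F5 | step 10 | 3α-benzyloxy-4α-(benzyloxymethoxy)-9α-iodo-5βH,7αH-eudesman-8β-ol | c4ccccc4CO[C@@H]1CC[C@]2(C)[C@H](I)[C@@H](O)[C@@H](C(C)C)C[C@@H]2[C@]1(C)OCOCc3ccccc3
F6 | step 13 | 4α-hydroxy-8-oxo-5βH,7αH-eudesman-3α-yl 2-[bis(2,2,2-trifluoroethoxy)phosphoryl]propanoate (both epimers at the phosphonate carbon) | CC(C(=O)O[C@@H]1CC[C@]2(C)CC(=O)[C@@H](C(C)C)C[C@@H]2[C@]1(C)O)P(=O)(OCC(F)(F)F)OCC(F)(F)F
F7 | step 14 | cyclic 3α,4α-(1-methoxyethylidene) orthoester of 18 (both epimers at the orthoester carbon) | COC1(C)O[C@@H]2CC[C@]3(C)CC(=O)[C@@H](C(C)C)C[C@@H]3[C@]2(C)O1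
F8 | step 14 | 4α-acetoxy-3α-hydroxy-5βH,7αH-eudesman-8-one | O[C@@H]1CC[C@]2(C)CC(=O)[C@@H](C(C)C)C[C@@H]2[C@]1(C)OC(C)=O
A1 | alternative 1 | cis-4,10-dimethyldecalin-9-one 3-ethylene ketal (eudesmane numbering) | C12(OCCO1)CC[C@]3(C)C(=O)CCC[C@@H]3[C@@H]2C
A2 | alternative 1 | cis-fused hydrindanone 3-ethylene ketal lacking C8 (carbonyl C9 bonded to C7) | C12(OCCO1)CC[C@]3(C)C(=O)CC[C@@H]3[C@@H]2C
A3 | alternative 2 | cis-fused decalin-8-one 3-trimethylsilyl enol ether | C[Si](C)(C)OC1=C(C)[C@H]2CCC(=O)C[C@@]2(C)CC1
A4 | alternative 2 | 4-[(1-hydroxycyclopropyl)methyl]-2,4-dimethylcyclohex-2-en-1-one | O=C1CC[C@](C)(CC2(O)CC2)C=C1C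
A5 | alternative 3 | 3α,4α-dihydroxy-5βH-eudesman-8-one ethylene ketal | O[C@@H]1CC[C@]2(C)CC3(OCCO3)[C@@H](C(C)C)C[C@@H]2[C@]1(C)O
A6 | alternative 3 | 3-[2-acetyl-5,5-(ethylenedioxy)-4-isopropyl-1-methylcyclohexyl]propanal | O=CCC[C@]1(C)CC2(OCCO2)[C@@H](C(C)C)C[C@@H]1C(C)=O
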